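The constants of flask beta are not given, so they are read from the runs. At 25.0 s beta holds 9% product and 94% substrate, as fractions of the charge. Zeta, with about half the charge, shows 9% product at 20.0 s against 6% in beta. Each reading scatters by 1.5 percentage points, so fractions are taken as independent of the charge here, and zeta's longer curve serves for beta.

| flask | substrate | gas phase | remark | time |
|---|---|---|---|---|
| beta | 29 mM | 0.97 mM (held) | the very flask that is asked about, followed so far |  |
| zeta | 14 mM | 0.97 mM (held) | run made earlier |  |
| flask | 29 mM | 0.97 mM (held) |  | 2.5 min |

| run | time / s | product / % | substrate / % |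
|---|---|---|---|
| beta | 10.0 | 3 | 97 |
| beta | 12.0 | 3 | 96 |
| beta | 15.0 | 5 | 96 |
| beta | 20.0 | 6 | 92 |
| beta | 25.0 | 9 | 94 |
| zeta | 10.0 | 1 | 97 |
| zeta | 12.0 | 5 | 97 |
| zeta | 20.0 | 9 | 94 |
| zeta | 30.0 | 7 | 92 |
| zeta | 50.0 | 15 | 88 |
| zeta | 60.0 | 14 | 84 |
| zeta | 120 | 25 | 75 |

(standard deviation of a reading: 1.5 percentage points)

- at the start none of the gas phase is in solution

- the product standing at 2.5 min, as a percentage of the substrate charged
- the change that raises the amount of product at 2.5 min, in percent of the substrate charged most ("none" if none brings more than 2 percentage points) (larch / cedar / none)
- amount of product at 2.5 min, in percent of the substrate charged, after larch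

- larch: doubling the saturation concentration of gas phase, all else as stated
- cedar: doubling the transfer coefficient of the gas phase, all else as stated

Zeta gained 14% in its first minute and 11 points in its second. That ratio, 0.786, is the shrink factor: each minute's gain over the one before, as in a pseudo-first-order approach. It rests on a difference of readings, so it is rough.

Summing the shrinking gains gives 29.6% product in beta at 2.5 min. Leave the gas transfer alone. Beta, at twice the charge of zeta, holds 9% by 25.0 s, and zeta holds 9% by 20.0 s and 7% by 30.0 s. The percent pace of beta is thus like that of zeta within the scatter, so this reckoning does not read gas supply as the cap and rejects cedar. With each gain taken as doubled by larch, the sum doubles to a rough mark of 59.2%.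

The forecast says 33%, larch and 55% after larch, holding that “Dissolved gas therefore sits near saturation”.

The flask gives 29.2%. The best change is larch, worth 19 points against 0.1 points for cedar, and larch ends at 48.7%.

    substrate + dissolved gas ⇌ product (K = 900 M⁻¹, k = 3.20 M⁻¹ s⁻¹)
    gas phase ⇌ dissolved gas, rate k2*(csat - [dissolved gas]) (kL = 6.90 s⁻¹)

The shrink factor gave 29.6% where the flask stands at 29.2%. The neighbouring flask is the same charge read at 1.5 min. The same sum, stopped there, gives 19.8% product. That neighbouring flask holds 20.8% product, with 79% of the substrate left.

The data were generated by integration with constants of no real substance; scatter was added.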